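- 4.33 was the number I began from: the rate of reagent use by second substrate over that by starting material, the split, a selectivity factor. Reagent and catalyst stand in both rates, so they and time drop out, leaving 5200 L² mol⁻² s⁻¹ c(second substrate) over 1200 L² mol⁻² s⁻¹ c(starting material).

| setting | amber | red | teal | green |
|---|---|---|---|---|
| starting material | 0.050 M | 0.050 M | 0.050 M | 0.050 M |
| reagent | 0.0300 M | 0.0300 M | 0.0300 M | 0.0300 M |
| second substrate | 0.0500 M | 0.0500 M | 0.0500 M (fed, over 10.0 s) | 0.0500 M |
| catalyst | 1.2 mM | 1.2 mM | 1.2 mM | 1.2 mM |
| time | 10 s |  | 10 s | 10 s |
| remark | plug flow through a tube for 10 s, no back-mixing | a single well-mixed tank run continuously and read at steady state, 10 s in it on average | all but second substrate at the start; second substrate goes in evenly over 10.0 s, the run ends at 10 s | a closed flask charged with all of it at once and left for 10 s |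

1. the set-up with the highest amount of target at the outlet or at the end, in percent of the starting material put in ("none" if the first two lie within 2 percentage points) (amber / red / teal / green / none)
2. amount of target at the outlet or at the end, in percent of the starting material put in, amber
3. amount of target at the outlet or at the end, in percent of the starting material put in, red
4. amount of target at the outlet or at the end, in percent of the starting material put in, teal
5. amount of target at the outlet or at the end, in percent of the starting material put in, green

- the stated concentrations are those of everything mixed, before any reaction; amounts are the same in each set-up
- the feed brings no volume worth counting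
- run time (amber): 10 s

- For the low extreme I put the whole second substrate in at the start and held the split at its charge value. Reagent, at 0.0300 M, is the limiting reagent, less than the two substrates together, and target takes one part in one plus the split. With the whole 0.0300 M used, that gave 11.2% of the starting material, my figure for amber and green, whose histories are alike.
- For the high extreme I took no second substrate and held c(starting material) at its charge. Reagent then decayed at 0.0720 s⁻¹ and gave 30.8%.
- I placed teal between them, since its feed climbs from nothing to the full charge. The amount fed averages 0.0250 M over the run, and I took that as a rough level, counting none of it as consumed. With a split of 2.17 and the whole reagent used, I got 18.9%, an estimate and not a bound. I made no reckoning for red.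
- The forecast named teal, with amber 11.8% (10.5% to 13.2%), red 8.9% (8.2% to 9.6%), teal 18.8% (16.5% to 21%) and green 11.8% (10.5% to 13.2%). Its ground was “feeding it slowly leaves more reagent for the target early on”.
- The simulation gave teal as best, with amber 11.5%, red 8.87%, teal 19.2% and green 11.5%.

    starting material + reagent + catalyst → catalyst + target (k1 = 1200 L² mol⁻² s⁻¹)
    second substrate + reagent + catalyst → catalyst + second product (k2 = 5200 L² mol⁻² s⁻¹)
    starting material ⇌ dormant form (K3 = 0.55, k3 = 0.043 s⁻¹)

- In teal the split read 2.5 at 5.43 s, below the 4.33 of the charge, and teal ended with 1.54 of second product per target, against 3.87 in amber. In the neighbour of teal with 0.0020 M of catalyst, the split taken from what stood at the end was 5.40, against 5.13 in teal, and that neighbour ended with target at 24.6%.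

(Its constants were drawn at random within sensible limits; the run is a simulation.)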